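The runs stem from a simulated flask with constants of no real substance; scatter was added.

X, the complex, is taken to exchange ligands for J step by step, each step pseudo-first-order in J. D then follows one clock in every flask with this X charge: the exposure θ, the time integral of J.

| flask | X | J | remark | time |
|---|---|---|---|---|
| spring | 20 mM | 30 mM | run made earlier |  |
| summer | 20 mM | 270 mM | run made earlier |  |
| green | 20 mM | 25.0 mM |  | 15 min |
| blue | 20 mM | 50.0 mM |  | 15 min |
| red | 20 mM | 100 mM |  | 15 min |
| amber | 20 mM | 200 mM |  | 15 min |

| run | time / min | D / % |
|---|---|---|
| spring | 0.833 | 0 |
| spring | 1.50 | 0 |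
| spring | 3.00 | 2.0 |
| spring | 6.00 | 5.5 |
| spring | 10.0 | 9.9 |
| summer | 2.00 | 25.7 |
| summer | 4.00 | 36.4 |
| summer | 6.00 | 34.7 |
| summer | 8.00 | 29.2 |
| summer | 10.0 | 23.1 |

(standard deviation of a reading: 0.5 percentage points)

- the numbers in the tables scatter with a standard deviation of 0.5 percentage points
- "hardly changes" means that all values lie within two and a half points (for a concentration: within two and a half percent of the largest)

- amount of D at the end, in percent of the X charged for green, blue, red, amber, in this order
- the shape of the row from first to last (falls all the way / rises all the way / falls, then rises / hardly changes / rises, then falls)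

Three given numbers could matter. The scatter, 0.5 percentage points, is small beside the summer rise from 25.7% to 36.4%. The summer peak time is coarse, but the readings at 4.00 min and 6.00 min are 36.4% and 34.7%, so an error there moves a flask's side of the peak more than its height. The X charge matters through J loss: at least two J per X reaching D make 40.0 mM, more than green's charge, so J is the limiting reagent there, whereas amber holds 200 mM.

My own reckoning starts with J held at its charge, which gives red 1500 mM·min. The second round subtracts the mean loss, taken as one X charge:

θ_p = (270 mM − 20 mM) × 4.00 min = 1000 mM·min

blue: 450 mM·min; red: 1200 mM·min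

Here θ_p is the exposure at which D peaks. Summer on the same terms has 500 mM·min at 2.00 min. Blue therefore lies just under 25.7%, and red between 34.7% and 36.4%. A third round, for flasks past the peak, takes the mean loss as 60.0 mM:

amber: 2100 mM·min; summer at 10.0 min: 2100 mM·min

So amber lies near 23.1%. For green the subtraction overshoots, so first-round values serve: 375 mM·min against spring's 300 mM·min, which puts green just above 9.9%.

The forecast gives 9%, 24%, 35% and 18%, shape rises, then falls: “Green is J-starved, while amber has already passed its maximum.” Its amber stands below my reckoning.

The flasks give 10.7%, 23.9%, 36.1% and 24.3%, shape rises, then falls.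

    D + J → G + E (k = 0.0200 /M/s)
    Z + J → G + D (k = 0.0860 /M/s)
    G + J ⇌ L, settled at all times (K = 7400 /M)
    X + J → G + Z (k = 0.0210 /M/s)

Amber stands 6.3 points above the forecast, with J down to 50.6% of its charge at 15.0 min. Red's J, 59.8% of charge at 7.50 min and 38.5% at the end, integrates by Simpson's rule to 944 mM·min, close to θ_p at 1000 mM·min. Amber's 63.5% and 50.6% give 2020 mM·min, twice red's, and amber holds D at 24.3% beside E, the complex with three exchanged, at 65.5%.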